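Numbering: ring C1 carries the OH between the two carbon substituents, C2 the chain, C4 the second OH and C6 the methyl. The chain runs from benzylic C1' to C15', with the ketone at C5' and the carbinol at C13'.
Cuts: C4'-C5' and C12'-C13' in the chain (each an allylbarium/enal union), then ring bonds C3-C4, C1-C2 and C1-C6.
Enabling feature: the ring is a 2,6-disubstituted hydroquinone whose C4 oxygen lies between two ring CH groups (C3, C5) and whose C1 oxygen lies between C2 and C6. A propenyl(methoxy)carbene chromium complex (C4, C5, C6 and the methyl), one CO ligand (C1) and a terminal alkyne (C2, C3) that already carries C1'-C4' assemble exactly this pattern.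
Forward order: the only ring is built first on the C1'-C4' enyne, the methoxyphenol is exchanged at once for a bis-silylated hydroquinone, and C4' becomes a chloride. Nerol (C5'-C12') is joined to prenal (C13'-C15' and its methyls) at C12'-C13', and the two halves are joined last at C4'-C5'.
Stereochemistry: C13' (R) comes from CBS reduction of the C13' dienone, Z C6'=C7' from nerol, E C10'=C11' from the SeO2 oxidation, and E C2'=C3' from SN2' opening of isoprene monoxide. Both allylbarium reagents keep their alkene geometry.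

Key step: step 5

Step 1
Reactants: 1 2-methyl-2-vinyloxirane (isoprene monoxide, racemic)
Product: 2 (E)-4-chloro-2-methylbut-2-en-1-ol
Conditions: TiCl4, CH2Cl2, -80 °C
Reagents that add atoms: titanium tetrachloride, Cl[Ti](Cl)(Cl)Cl
Why: Lewis-acid-mediated SN2' opening of a vinyl epoxide, well precedented for this epoxide, in which TiCl4 activates the oxirane oxygen and delivers chloride to the vinyl terminus as the tertiary C-O bond breaks, and this should set the E C2'=C3' alkene with C4' as the alcohol and C1' as the chloride.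

Step 2
Reactants: 2 (E)-4-chloro-2-methylbut-2-en-1-ol
Product: 3 (E)-tert-butyl[(4-chloro-2-methylbut-2-en-1-yl)oxy]dimethylsilane
Conditions: TBSCl, imidazole, CH2Cl2, 0 °C
Reagents that add atoms: tert-butyldimethylsilyl chloride, CC(C)(C)[Si](C)(C)Cl
Why: Imidazole-promoted silylation of a primary alcohol, run cold and briefly so that the allylic chloride is not attacked by the base.

Step 3
Reactants: 3 (E)-tert-butyl[(4-chloro-2-methylbut-2-en-1-yl)oxy]dimethylsilane; 4 ethynylmagnesium bromide
Product: 5 (E)-tert-butyldimethyl[(2-methylhex-2-en-5-yn-1-yl)oxy]silane (skipped enyne: C1'-C4' plus the future ring atoms C2 and C3)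
Conditions: CuI (10 mol %), THF, 0 to 40 °C
Reagents that add atoms: none
Why: Copper-catalysed alkynyl Grignard/allyl halide coupling, which should proceed by direct SN2 displacement because the SN2' terminus C3' is fully substituted, giving the 1,4-enyne with the E alkene untouched.

Step 4
Reactants: 6 (E)-1-bromoprop-1-ene; 7 chromium hexacarbonyl
Product: 10 pentacarbonyl[(E)-1-methoxybut-2-enylidene]chromium, via (E)-prop-1-enyllithium 8 (not isolated), via lithium acylchromate 9 (not isolated)
Conditions: t-BuLi (2 equiv), Et2O, -78 °C; Cr(CO)6, Et2O, 0 °C to rt; Me3OBF4, CH2Cl2, rt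
Reagents that add atoms: trimethyloxonium tetrafluoroborate, C[O+](C)C.F[B-](F)(F)F
Why: Fischer carbene synthesis, that is bromine-lithium exchange with retention of alkene geometry, addition of the alkenyllithium to a CO ligand, and O-methylation of the acylate by the oxonium salt.

Step 5
Reactants: 10 pentacarbonyl[(E)-1-methoxybut-2-enylidene]chromium; 5 (E)-tert-butyldimethyl[(2-methylhex-2-en-5-yn-1-yl)oxy]silane
Product: 12 2-[(E)-4-(tert-butyldimethylsilyloxy)-3-methylbut-2-enyl]-4-methoxy-6-methylphenol, via tricarbonylchromium arene complex 11 (not isolated)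
Conditions: THF, 50 °C, argon; then air, Et2O, rt
Reagents that add atoms: none
Why: Heating expels one CO from 10, the alkyne binds and inserts into the Cr=C bond with its unsubstituted terminus joining the carbene carbon (C3-C4), and migration of a CO ligand onto the new alkenylcarbene carbon (C1-C2) produces a chromium-bound dienylketene. The single ring closes by 6π electrocyclisation of that ketene, which makes C1-C6, and enolisation of the cyclohexadienone gives the phenol as its Cr(CO)3 complex 11, which air demetalates to 12. The closest known reaction type is this very one, the Dötz benzannulation of alkenyl(alkoxy)carbene chromium complexes with terminal alkynes, a formal (3+2+1) assembly leading to 4-alkoxyphenols. No stereocentre is created, and the geometry of the propenyl unit disappears on aromatisation. The one selectivity required is the orientation of alkyne insertion, and the size difference between H and the C1' methylene on the triple bond directs the substituted carbon to the position next to the CO-derived C1. The trisubstituted alkene, the silyl ether and the doubly activated C1' methylene are spectators, because the medium is neutral and the alkene of a 1,4-enyne lies too close to the triple bond to be reached by the alkenylcarbene intermediate.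

Step 6
Reactants: 12 2-[(E)-4-(tert-butyldimethylsilyloxy)-3-methylbut-2-enyl]-4-methoxy-6-methylphenol
Product: 13 2-[(E)-4-(tert-butyldimethylsilyloxy)-3-methylbut-2-enyl]-6-methyl-1,4-benzoquinone
Conditions: PhI(OAc)2, MeCN/H2O, 0 °C
Reagents that add atoms: water, O
Why: Hypervalent-iodine oxidative demethylation of a 4-methoxyphenol (activation of the phenol at iodine, addition of water at C4, loss of methanol), done here so that no oxidant ever meets the finished polyene chain.

Step 7
Reactants: 13 2-[(E)-4-(tert-butyldimethylsilyloxy)-3-methylbut-2-enyl]-6-methyl-1,4-benzoquinone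
Product: 14 2-[(E)-4-(tert-butyldimethylsilyloxy)-3-methylbut-2-enyl]-6-methylbenzene-1,4-diol
Conditions: Na2S2O4, THF/H2O, rt, argon
Reagents that add atoms: none
Why: Dithionite reduction of a 1,4-benzoquinone, a neutral two-electron reduction that leaves alkene and silyl ether alone.

Step 8
Reactants: 14 2-[(E)-4-(tert-butyldimethylsilyloxy)-3-methylbut-2-enyl]-6-methylbenzene-1,4-diol
Product: 15 bis(triisopropylsilyl) ether of 14 (both phenolic oxygens as OTIPS, C4' still OTBS)
Conditions: TIPSOTf, 2,6-lutidine, CH2Cl2, 0 °C to rt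
Reagents that add atoms: triisopropylsilyl triflate, CC(C)[Si](C(C)C)(C(C)C)OS(=O)(=O)C(F)(F)F
Why: Silyl triflate/lutidine silylation is reactive enough for the C1 hydroxyl flanked by C2 and C6 and gives aryl ethers that resist organometallics and acid yet leave with fluoride.

Step 9
Reactants: 15 bis(triisopropylsilyl) ether of 14
Product: 16 (E)-2-methyl-4-[3-methyl-2,5-bis(triisopropylsilyloxy)phenyl]but-2-en-1-ol
Conditions: CSA (cat.), MeOH/CH2Cl2, 0 °C
Reagents that add atoms: none
Why: Acid-catalysed methanolysis discriminates by silyl ether class, the primary alkyl TBS ether being cleaved far faster than bulky aryl TIPS ethers.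

Step 10
Reactants: 16 (E)-2-methyl-4-[3-methyl-2,5-bis(triisopropylsilyloxy)phenyl]but-2-en-1-ol
Product: 17 (E)-1-chloro-2-methyl-4-[3-methyl-2,5-bis(triisopropylsilyloxy)phenyl]but-2-ene (C4' chloride)
Conditions: NCS, Me2S, CH2Cl2, -30 to 0 °C
Reagents that add atoms: N-chlorosuccinimide, O=C1CCC(=O)N1Cl
Why: Corey-Kim chlorination, in which chloride displaces an alkoxysulfonium salt in SN2 fashion, converts primary allylic alcohols to chlorides without allylic transposition or loss of E geometry.

Step 11
Reactants: 18 nerol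
Product: 19 neryl tert-butyldimethylsilyl ether
Conditions: TBSCl, imidazole, DMF, rt
Reagents that add atoms: tert-butyldimethylsilyl chloride, CC(C)(C)[Si](C)(C)Cl
Why: Standard silylation of a primary alcohol, which masks C5'-O in a form that tolerates the later organobarium step.

Step 12
Reactants: 19 neryl tert-butyldimethylsilyl ether
Product: 20 (2E,6Z)-8-(tert-butyldimethylsilyloxy)-2,6-dimethylocta-2,6-dien-1-ol
Conditions: SeO2 (cat.), t-BuOOH, CH2Cl2, 0 °C to rt
Reagents that add atoms: tert-butyl hydroperoxide, CC(C)(C)OO (oxygen relayed through SeO2, O=[Se]=O)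
Why: Catalytic SeO2 allylic oxidation (ene reaction, then [2,3]-sigmatropic shift) attacks the remote, more electron-rich trisubstituted alkene at its E methyl group, oxygenating C12' and fixing E C10'=C11'.

Step 13
Reactants: 20 (2E,6Z)-8-(tert-butyldimethylsilyloxy)-2,6-dimethylocta-2,6-dien-1-ol
Product: 21 (2Z,6E)-8-chloro-3,7-dimethylocta-2,6-dien-1-yl tert-butyldimethylsilyl ether
Conditions: NCS, Me2S, CH2Cl2, -30 to 0 °C
Reagents that add atoms: N-chlorosuccinimide, O=C1CCC(=O)N1Cl
Why: Corey-Kim chlorination of a primary allylic alcohol, which proceeds by SN2 displacement and retains both alkene geometries.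

Step 14
Reactants: 21 (2Z,6E)-8-chloro-3,7-dimethylocta-2,6-dien-1-yl tert-butyldimethylsilyl ether; 22 3-methylbut-2-enal (prenal)
Product: 24 racemic (6E,10Z)-12-(tert-butyldimethylsilyloxy)-2,6,10-trimethyldodeca-2,6,10-trien-4-ol, via allylbarium chloride 23 (not isolated)
Conditions: lithium biphenylide (2 equiv), BaI2, THF, rt; 21, -78 °C; 22, -78 °C
Reagents that add atoms: none
Why: Allylbarium carbonyl addition, in which active zerovalent barium inserts at -78 °C to give a configurationally stable allylmetal that adds 1,2 to the enal through its unsubstituted α carbon C12', so C12'-C13' forms with the E alkene kept and C13' still racemic.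

Step 15
Reactants: 24 racemic (6E,10Z)-12-(tert-butyldimethylsilyloxy)-2,6,10-trimethyldodeca-2,6,10-trien-4-ol
Product: 25 (6E,10Z)-12-(tert-butyldimethylsilyloxy)-2,6,10-trimethyldodeca-2,6,10-trien-4-one
Conditions: MnO2, CH2Cl2, rt
Reagents that add atoms: none
Why: MnO2 oxidation of an allylic alcohol under neutral heterogeneous conditions, so the C10'=C11' alkene should stay out of conjugation.

Step 16
Reactants: 25 (6E,10Z)-12-(tert-butyldimethylsilyloxy)-2,6,10-trimethyldodeca-2,6,10-trien-4-one
Product: 26 (4R,6E,10Z)-12-(tert-butyldimethylsilyloxy)-2,6,10-trimethyldodeca-2,6,10-trien-4-ol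
Conditions: (S)-Me-CBS oxazaborolidine, catecholborane, toluene, -78 °C
Reagents that add atoms: none
Why: Corey-Bakshi-Shibata reduction, in which the ketone binds the (S)-oxazaborolidine with the conjugated isobutenyl group in the role of the large substituent and the C12' methylene as the small one, so hydride should reach the Si face of C13' and give the R carbinol, in the same sense as acetophenone gives the R alcohol.

Step 17
Reactants: 26 (4R,6E,10Z)-12-(tert-butyldimethylsilyloxy)-2,6,10-trimethyldodeca-2,6,10-trien-4-ol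
Product: 27 bis(tert-butyldimethylsilyl) ether of (2Z,6E,9R)-3,7,11-trimethyldodeca-2,6,10-triene-1,9-diol
Conditions: TBSCl, imidazole, DMF, rt
Reagents that add atoms: tert-butyldimethylsilyl chloride, CC(C)(C)[Si](C)(C)Cl
Why: Standard silylation that occurs at oxygen only, so the C13' configuration is untouched.

Step 18
Reactants: 27 bis(tert-butyldimethylsilyl) ether of (2Z,6E,9R)-3,7,11-trimethyldodeca-2,6,10-triene-1,9-diol
Product: 28 (2Z,6E,9R)-9-(tert-butyldimethylsilyloxy)-3,7,11-trimethyldodeca-2,6,10-trien-1-ol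
Conditions: HF·pyridine, pyridine, THF, 0 °C
Reagents that add atoms: none
Why: Buffered HF·pyridine cleaves the unhindered primary TBS ether much faster than the secondary one, a widely used steric discrimination mild enough for the ionisable C13' allylic ether.

Step 19
Reactants: 28 (2Z,6E,9R)-9-(tert-butyldimethylsilyloxy)-3,7,11-trimethyldodeca-2,6,10-trien-1-ol
Product: 29 (2Z,6E,9R)-9-(tert-butyldimethylsilyloxy)-3,7,11-trimethyldodeca-2,6,10-trienal
Conditions: MnO2, CH2Cl2, 0 °C to rt
Reagents that add atoms: none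
Why: MnO2 oxidation of a primary allylic alcohol, which as in the nerol-to-neral conversion should keep the Z geometry under neutral conditions, and the enal is used at once.

Step 20
Reactants: 17 (E)-1-chloro-2-methyl-4-[3-methyl-2,5-bis(triisopropylsilyloxy)phenyl]but-2-ene; 29 (2Z,6E,9R)-9-(tert-butyldimethylsilyloxy)-3,7,11-trimethyldodeca-2,6,10-trienal
Product: 31 (2E,6Z,10E,13R)-13-(tert-butyldimethylsilyloxy)-3,7,11,15-tetramethyl-1-[3-methyl-2,5-bis(triisopropylsilyloxy)phenyl]hexadeca-2,6,10,14-tetraen-5-ol (both C5' epimers), via allylbarium chloride 30 (not isolated)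
Conditions: lithium biphenylide (2 equiv), BaI2, THF, rt; 17, -78 °C; 29, -78 °C
Reagents that add atoms: none
Why: Allylbarium carbonyl addition, which should form C4'-C5' by 1,2-attack of the free α methylene C4' (the γ carbon C2' carries the arylmethyl group) with E C2'=C3' and Z C6'=C7' retained at -78 °C, and the C5' epimer mixture is erased in step 21.

Step 21
Reactants: 31 C5' alcohol (both epimers)
Product: 32 (2E,6Z,10E,13R)-13-(tert-butyldimethylsilyloxy)-3,7,11,15-tetramethyl-1-[3-methyl-2,5-bis(triisopropylsilyloxy)phenyl]hexadeca-2,6,10,14-tetraen-5-one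
Conditions: MnO2, CH2Cl2, rt
Reagents that add atoms: none
Why: MnO2 oxidation of the only free (allylic) alcohol, in a neutral medium that should neither move C2'=C3' into conjugation nor isomerise the Z enone.

Step 22
Reactants: 32 tris-silylated C5' ketone
Product: 33 2-[(2E,6Z,10E,13R)-13-hydroxy-3,7,11,15-tetramethyl-5-oxohexadeca-2,6,10,14-tetraenyl]-6-methylbenzene-1,4-diol (CNP0251818.2)
Conditions: TBAF, AcOH (1:1), THF, 0 °C to rt, argon
Reagents that add atoms: none
Why: Fluoride-induced desilylation of all three silyl ethers, with acetic acid buffering fluoride and phenoxide so that the C4' methylene is not enolised and argon protecting the hydroquinone, and C13' is not involved in any bond change.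

Compound list
1 | 2-methyl-2-vinyloxirane | CC1(C=C)CO1 | starting material
2 | (E)-4-chloro-2-methylbut-2-en-1-ol | OC/C(C)=C/CCl | intermediate
3 | (E)-tert-butyl[(4-chloro-2-methylbut-2-en-1-yl)oxy]dimethylsilane | CC(C)(C)[Si](C)(C)OC/C(C)=C/CCl | intermediate
4 | ethynylmagnesium bromide | C#C[Mg]Br | starting material
5 | (E)-tert-butyldimethyl[(2-methylhex-2-en-5-yn-1-yl)oxy]silane | CC(C)(C)[Si](C)(C)OC/C(C)=C/CC#C | intermediate
6 | (E)-1-bromoprop-1-ene | C/C=C/Br | starting material
7 | chromium hexacarbonyl | O=C=[Cr](=C=O)(=C=O)(=C=O)(=C=O)=C=O | starting material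
8 | (E)-prop-1-enyllithium | C/C=C/[Li] | intermediate
9 | lithium pentacarbonyl[(E)-1-oxidobut-2-enylidene]chromate | [Li+].[O-]C(/C=C/C)=[Cr](=C=O)(=C=O)(=C=O)(=C=O)=C=O | intermediate
10 | pentacarbonyl[(E)-1-methoxybut-2-enylidene]chromium | COC(/C=C/C)=[Cr](=C=O)(=C=O)(=C=O)(=C=O)=C=O | intermediate
11 | tricarbonylchromium η6-arene complex of 12 | CC(C)(C)[Si](C)(C)OC/C(C)=C/Cc1cc(OC)cc(C)c1O.O=C=[Cr](=C=O)=C=O | intermediate
12 | 2-[(E)-4-(tert-butyldimethylsilyloxy)-3-methylbut-2-enyl]-4-methoxy-6-methylphenol | CC(C)(C)[Si](C)(C)OC/C(C)=C/Cc1cc(OC)cc(C)c1O | intermediate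
13 | 2-[(E)-4-(tert-butyldimethylsilyloxy)-3-methylbut-2-enyl]-6-methyl-1,4-benzoquinone | CC(C)(C)[Si](C)(C)OC/C(C)=C/CC1=CC(=O)C=C(C)C1=O | intermediate
14 | 2-[(E)-4-(tert-butyldimethylsilyloxy)-3-methylbut-2-enyl]-6-methylbenzene-1,4-diol | CC(C)(C)[Si](C)(C)OC/C(C)=C/Cc1cc(O)cc(C)c1O | intermediate
15 | bis(triisopropylsilyl) ether of 14 | CC(C)(C)[Si](C)(C)OC/C(C)=C/Cc1cc(O[Si](C(C)C)(C(C)C)C(C)C)cc(C)c1O[Si](C(C)C)(C(C)C)C(C)C | intermediate
16 | (E)-2-methyl-4-[3-methyl-2,5-bis(triisopropylsilyloxy)phenyl]but-2-en-1-ol | OC/C(C)=C/Cc1cc(O[Si](C(C)C)(C(C)C)C(C)C)cc(C)c1O[Si](C(C)C)(C(C)C)C(C)C | intermediate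
17 | (E)-1-chloro-2-methyl-4-[3-methyl-2,5-bis(triisopropylsilyloxy)phenyl]but-2-ene | ClC/C(C)=C/Cc1cc(O[Si](C(C)C)(C(C)C)C(C)C)cc(C)c1O[Si](C(C)C)(C(C)C)C(C)C | intermediate
18 | nerol | CC(C)=CCC/C(C)=C\CO | starting material
19 | neryl tert-butyldimethylsilyl ether | CC(C)=CCC/C(C)=C\CO[Si](C)(C)C(C)(C)C | intermediate
20 | (2E,6Z)-8-(tert-butyldimethylsilyloxy)-2,6-dimethylocta-2,6-dien-1-ol | OC/C(C)=C/CC/C(C)=C\CO[Si](C)(C)C(C)(C)C | intermediate
21 | (2Z,6E)-8-chloro-3,7-dimethylocta-2,6-dien-1-yl tert-butyldimethylsilyl ether | ClC/C(C)=C/CC/C(C)=C\CO[Si](C)(C)C(C)(C)C | intermediate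
22 | 3-methylbut-2-enal | CC(C)=CC=O | starting material
23 | allylbarium chloride from 21 (barium on C12') | Cl[Ba]C/C(C)=C/CC/C(C)=C\CO[Si](C)(C)C(C)(C)C | intermediate
24 | racemic (6E,10Z)-12-(tert-butyldimethylsilyloxy)-2,6,10-trimethyldodeca-2,6,10-trien-4-ol | CC(C)=CC(O)C/C(C)=C/CC/C(C)=C\CO[Si](C)(C)C(C)(C)C | intermediate
25 | (6E,10Z)-12-(tert-butyldimethylsilyloxy)-2,6,10-trimethyldodeca-2,6,10-trien-4-one | CC(C)=CC(=O)C/C(C)=C/CC/C(C)=C\CO[Si](C)(C)C(C)(C)C | intermediate
26 | (4R,6E,10Z)-12-(tert-butyldimethylsilyloxy)-2,6,10-trimethyldodeca-2,6,10-trien-4-ol | CC(C)=C[C@H](O)C/C(C)=C/CC/C(C)=C\CO[Si](C)(C)C(C)(C)C | intermediate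
27 | bis(tert-butyldimethylsilyl) ether of (2Z,6E,9R)-3,7,11-trimethyldodeca-2,6,10-triene-1,9-diol | CC(C)=C[C@H](O[Si](C)(C)C(C)(C)C)C/C(C)=C/CC/C(C)=C\CO[Si](C)(C)C(C)(C)C | intermediate
28 | (2Z,6E,9R)-9-(tert-butyldimethylsilyloxy)-3,7,11-trimethyldodeca-2,6,10-trien-1-ol | CC(C)=C[C@H](O[Si](C)(C)C(C)(C)C)C/C(C)=C/CC/C(C)=C\CO | intermediate
29 | (2Z,6E,9R)-9-(tert-butyldimethylsilyloxy)-3,7,11-trimethyldodeca-2,6,10-trienal | CC(C)=C[C@H](O[Si](C)(C)C(C)(C)C)C/C(C)=C/CC/C(C)=C\C=O | intermediate
30 | allylbarium chloride from 17 (barium on C4') | Cl[Ba]C/C(C)=C/Cc1cc(O[Si](C(C)C)(C(C)C)C(C)C)cc(C)c1O[Si](C(C)C)(C(C)C)C(C)C | intermediate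
31 | (2E,6Z,10E,13R)-13-(tert-butyldimethylsilyloxy)-3,7,11,15-tetramethyl-1-[3-methyl-2,5-bis(triisopropylsilyloxy)phenyl]hexadeca-2,6,10,14-tetraen-5-ol, both C5' epimers | CC(C)=C[C@H](O[Si](C)(C)C(C)(C)C)C/C(C)=C/CC/C(C)=C\C(O)C/C(C)=C/Cc1cc(O[Si](C(C)C)(C(C)C)C(C)C)cc(C)c1O[Si](C(C)C)(C(C)C)C(C)C | intermediate
32 | (2E,6Z,10E,13R)-13-(tert-butyldimethylsilyloxy)-3,7,11,15-tetramethyl-1-[3-methyl-2,5-bis(triisopropylsilyloxy)phenyl]hexadeca-2,6,10,14-tetraen-5-one | CC(C)=C[C@H](O[Si](C)(C)C(C)(C)C)C/C(C)=C/CC/C(C)=C\C(=O)C/C(C)=C/Cc1cc(O[Si](C(C)C)(C(C)C)C(C)C)cc(C)c1O[Si](C(C)C)(C(C)C)C(C)C | intermediate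
33 | 2-[(2E,6Z,10E,13R)-13-hydroxy-3,7,11,15-tetramethyl-5-oxohexadeca-2,6,10,14-tetraenyl]-6-methylbenzene-1,4-diol | CC(C)=C[C@H](O)C/C(C)=C/CC/C(C)=C\C(=O)C/C(C)=C/Cc1cc(O)cc(C)c1O | target

Total step count: 22.
Longest linear sequence: 12 steps, from nerol through steps 11-19 and 20-22. The arene branch (steps 1-3, 5-10 and 20-22) is equally long.

Steps most likely to fail

Step 20 (fragment union). Three processes may erode the coupling:
- self-coupling of the allylbarium with unreacted chloride;
- attack through C2' instead of C4';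
- proton transfer from the doubly activated C1' methylene.

The C4' nucleophile would then be changed from an allylmetal to a sulfonyl carbanion, setting out from 17. PhSO2Na in DMF should give the allyl phenyl sulfone F1. Its lithio derivative (n-BuLi, THF, -78 °C) reacts at the sulfonyl-bearing carbon and adds to enal 29 to give the β-hydroxy sulfone F2. MnO2 oxidises this allylic alcohol to the β-keto sulfone F3. SmI2 in THF/MeOH at -78 °C removes the sulfonyl group, and the route is rejoined at ketone 32.

Step 16 (C13' stereocentre). Facial discrimination may be poor, because the isobutenyl group and the branched C12' arm differ little in effective size. The stereocentre would then be secured by resolution instead of reduction, setting out from racemic alcohol 24, and steps 15 and 16 are dropped. A Sharpless kinetic resolution (Ti(OiPr)4, L-(+)-DIPT, about 0.6 equiv t-BuOOH, 4 Å sieves, CH2Cl2, -20 °C) acts only on the allylic-alcohol alkene. It should consume the S enantiomer as the erythro epoxy alcohol F4 and leave the R alcohol, rejoining the route at 26.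

Step 22 (global desilylation). Three processes may spoil the last step:
- migration of C2'=C3' into conjugation;
- Z-to-E drift at C6'=C7' during the long exposure that the secondary silyl ether needs;
- aerial oxidation of the liberated hydroquinone.

The endgame would then be rerouted through the quinone oxidation level, setting out from 32.
- A short treatment with buffered TBAF at low temperature removes only the two aryl silyl groups and gives the hydroquinone silyl ether F5.
- Ag2O in Et2O oxidises it to the air-stable quinone silyl ether F6.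
- HF·pyridine in THF, which is acidic and non-enolising, frees the C13' hydroxyl to give the quinone alcohol F7.
- Na2S2O4 in THF/H2O reduces F7 under neutral conditions, arriving at 33.

Further compounds
F1 | step 20 | (E)-2-methyl-4-[3-methyl-2,5-bis(triisopropylsilyloxy)phenyl]but-2-enyl phenyl sulfone | O=S(=O)(c1ccccc1)C/C(C)=C/Cc1cc(O[Si](C(C)C)(C(C)C)C(C)C)cc(C)c1O[Si](C(C)C)(C(C)C)C(C)C
F2 | step 20 | C4'-phenylsulfonyl derivative of alcohol 31 (β-hydroxy sulfone, isomer mixture at C4' and C5') | CC(C)=C[C@H](O[Si](C)(C)C(C)(C)C)C/C(C)=C/CC/C(C)=C\C(O)C(/C(C)=C/Cc1cc(O[Si](C(C)C)(C(C)C)C(C)C)cc(C)c1O[Si](C(C)C)(C(C)C)C(C)C)S(=O)(=O)c1ccccc1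
F3 | step 20 | C4'-phenylsulfonyl derivative of ketone 32 (β-keto sulfone) | CC(C)=C[C@H](O[Si](C)(C)C(C)(C)C)C/C(C)=C/CC/C(C)=C\C(=O)C(/C(C)=C/Cc1cc(O[Si](C(C)C)(C(C)C)C(C)C)cc(C)c1O[Si](C(C)C)(C(C)C)C(C)C)S(=O)(=O)c1ccccc1
F4 | step 16 | (13'S,14'S)-14',15'-epoxy alcohol from the S enantiomer of 24 | CC1(C)O[C@H]1[C@@H](O)C/C(C)=C/CC/C(C)=C\CO[Si](C)(C)C(C)(C)C
F5 | step 22 | 13'-O-tert-butyldimethylsilyl ether of 33 | CC(C)=C[C@H](O[Si](C)(C)C(C)(C)C)C/C(C)=C/CC/C(C)=C\C(=O)C/C(C)=C/Cc1cc(O)cc(C)c1O
F6 | step 22 | 1,4-benzoquinone corresponding to F5 | CC(C)=C[C@H](O[Si](C)(C)C(C)(C)C)C/C(C)=C/CC/C(C)=C\C(=O)C/C(C)=C/CC1=CC(=O)C=C(C)C1=O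
F7 | step 22 | 1,4-benzoquinone corresponding to 33 | CC(C)=C[C@H](O)C/C(C)=C/CC/C(C)=C\C(=O)C/C(C)=C/CC1=CC(=O)C=C(C)C1=O
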